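**Retrosynthetic overview**
1. Locants: the carbocycle is numbered as bicyclo[4.2.0]octane. C1 is the methylated fusion carbon, C2 the peroxide CH, C3 the methylated alkene carbon, C4 the alkene CH, C5 the methylated peroxide carbon, C6 the fusion CH, C7 the carbon bearing methyl and pyronyl, C8 the CHMe carbon.
2. Feature used: ring C1–C6 carries methyl at C1, C3 and C5 and oxygen at C2 and C5. This is the pattern of the para-quinol of 2,4,6-trimethylphenol (phenol carbon = C2, para carbon = C5). The cyclobutane C6–C7–C8–C1 sits on one of the former ring C=C bonds, and the carbon substituent of C7 lies on the same, concave side as C5.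
3. Late disconnections: the 1,2-dioxane ring (C2–O, C5–O) comes from singlet-oxygen [4+2] on the C2=C3–C4=C5 diene. The pyrone ring comes from a C7 aldehyde and a β-keto ester dianion. The diene comes from the C2 ketone through a dienyl triflate, after reductive scission of a temporary C5–O–CH2–C7 ether.
4. Central disconnection: that ether is the tether of a retro-[2+2] across C6–C7 and C1–C8. It leads to an achiral quinol ether, made in one step from the phenol and tiglyl alcohol.
5. Ring order forward: six-membered carbocycle (from the arene), cyclobutane and temporary tetrahydrofuran together (step 2), tetrahydrofuran opened (step 3), pyrone (step 11), 1,2-dioxane (step 13).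

Key step: step 2

Assumption: no model predicts which antipode of the oxazaborolidine favours the photoadduct drawn over its mirror image, so the prolinol-derived catalyst is defined as whichever antipode proves to give 5.

**Step 1**
Reactants: 1 2,4,6-trimethylphenol; 2 (E)-2-methylbut-2-en-1-ol
Product: 3 4-[(E)-2-methylbut-2-enyloxy]-2,4,6-trimethylcyclohexa-2,5-dien-1-one
Conditions: PhI(OAc)2 (1.2 equiv), 2 (5 equiv, excess recovered), CH2Cl2, 0 °C to rt
Reagents that add atoms: none
Why: Oxidative dearomatisation of a para-alkylphenol with a hypervalent iodine reagent is the routine entry to oxygen-tethered cyclohexa-2,5-dienones; the alcohol should capture the oxidised ring at the para carbon because ortho capture gives the less stable linearly conjugated dienone, and no stereocentre arises because 3 has a mirror plane through C2 and C5.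

**Step 2**
Reactants: 3 quinol ether
Product: 5 (1R,5R,6S,7S,8S)-1,3,5,7,8-pentamethyl-5,7-(epoxymethano)bicyclo[4.2.0]oct-3-en-2-one, via triplet 1,4-biradical 4 (not isolated)
Conditions: hν (λ = 366 nm), AlBr3 adduct of 3,3-bis(3,5-dimethylphenyl)-1-(2,4,6-trifluorophenyl)tetrahydro-1H,3H-pyrrolo[1,2-c][1,3,2]oxazaborole (50 mol %; the enantiomer that gives 5 as drawn), deoxygenated CH2Cl2 (20 mM), −75 °C
Reagents that add atoms: none
Why: Proposed new method: the Lewis acid binds the dienone carbonyl and shifts its ππ* band to longer wavelength, so that at 366 nm mainly the complex is excited; after intersystem crossing the triplet enone attacks the tethered alkene from its β-carbon C6 at C7 to give biradical 4, which after spin inversion couples C1 with C8. The closest known reactions are the intramolecular [2+2] photocycloaddition of 4-(alk-3-enyl)cyclohexa-2,5-dienones and the enantioselective intramolecular enone–alkene photocycloaddition catalysed by AlBr3-activated oxazaborolidines; what is new is that the catalyst must distinguish two enantiotopic enones of one chromophore rather than two faces of one enone. The tetrahydrofuran ring (O, CH2, C7, C6, C5) closes 5-exo-trig, which is preferred over the 6-endo mode that would lead to the crossed adduct, and the cyclobutane (C6, C7, C8, C1) closes by radical recombination within 4. C6 and C7 follow from the tether, which reaches the ring only from the face of C5 that bears oxygen and so places CH2O endo and the C7 methyl exo; C1 follows from the cis fusion that the tricycle enforces; the C8 methyl ends up exo and cis to the C7 methyl both by retention of the E geometry and through the less crowded rotamer of 4; C5 becomes stereogenic, and all five centres receive their absolute sense, through the choice of enone. For that choice the complex can place boron syn to C1 or syn to C3, and each arrangement covers one ring face with a catalyst aryl group; only the arrangement that covers the C5-methyl face leaves the tether free, and in it the enone remote from the bulky boron centre should react. Chemoselectivity is needed against the lumiketone (type A) rearrangement and the dienone–phenol shift, and the short tether, the electron-rich trisubstituted alkene and the low temperature should secure it.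

**Step 3**
Reactants: 5 tricyclic photoadduct
Product: 7 endo-7-(hydroxymethyl)-1,3,5,7,8-pentamethylbicyclo[4.2.0]oct-4-en-2-one (C3 epimers), via samarium alkoxide-dienolate 6 (not isolated)
Conditions: SmI2 (2.5 equiv), THF–MeOH, −78 °C
Reagents that add atoms: none
Why: This is the vinylogous form of the SmI2 reduction of α-oxygenated ketones, known for γ-oxygenated α,β-unsaturated carbonyl compounds: two single-electron transfers to the enone expel the C5 alkoxide, whose C–O bond is well aligned with the π system of the flattened ring, and methanol protonates dienolate 6 kinetically at C3; the C5 centre is erased on purpose, the C3 centre is removed again in step 5, and the low temperature should hold back the slower opening of the C1–C8 cyclobutane bond.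

**Step 4**
Reactants: 7 hydroxy ketone
Product: 8 endo-7-[(tert-butyldimethylsilyloxy)methyl]-1,3,5,7,8-pentamethylbicyclo[4.2.0]oct-4-en-2-one
Conditions: TBSCl, imidazole, DMF, 0 °C to rt
Reagents that add atoms: tert-butyldimethylsilyl chloride (TBSCl), CC(C)(C)[Si](C)(C)Cl
Why: Standard silyl ether formation at the only hydroxyl group also takes the alcohol out of reversible hemiketal or oxa-Michael equilibria with the ketone, and no stereocentre is affected.

**Step 5**
Reactants: 8 silyl ether ketone
Product: 10 endo-7-[(tert-butyldimethylsilyloxy)methyl]-1,3,5,7,8-pentamethylbicyclo[4.2.0]octa-2,4-dien-2-yl trifluoromethanesulfonate, via potassium dienolate 9 (not isolated)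
Conditions: KN(SiMe3)2 (1.3 equiv), THF, −78 °C; then N-(5-chloropyridin-2-yl)bis(trifluoromethanesulfonimide), −78 to −20 °C
Reagents that add atoms: N-(5-chloropyridin-2-yl)bis(trifluoromethanesulfonimide), FC(F)(F)S(=O)(=O)N(c1ccc(Cl)cn1)S(=O)(=O)C(F)(F)F
Why: In this enol triflate synthesis C1 is quaternary, so the base can only remove the doubly activated (α and allylic) C3–H; the through-conjugated dienolate 9 is sulfonylated on oxygen, the C3 stereocentre disappears, and any conjugated enone isomer carried along converges on 9 by loss of its C5–H.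

**Step 6**
Reactants: 10 dienyl triflate
Product: 11 endo-7-[(tert-butyldimethylsilyloxy)methyl]-1,3,5,7,8-pentamethylbicyclo[4.2.0]octa-2,4-diene
Conditions: Pd(OAc)2 (10 mol %), PPh3 (20 mol %), HCO2H, n-Bu3N, DMF, 40 °C, argon, dark
Reagents that add atoms: none
Why: Palladium-catalysed formate reduction of an enol triflate replaces OTf at C2 by hydrogen with loss of CO2, leaves both double bonds in place and touches none of C1, C6, C7 and C8; the mild temperature is chosen because bicyclo[4.2.0]octa-2,4-dienes can open by retro-6π electrocyclisation on heating.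

**Step 7**
Reactants: 11 silyl ether diene
Product: 12 endo-(1,3,5,7,8-pentamethylbicyclo[4.2.0]octa-2,4-dien-7-yl)methanol
Conditions: n-Bu4NF, THF, 0 °C to rt, dark
Reagents that add atoms: none
Why: Fluoride-mediated silyl ether cleavage is chosen over acid because the trisubstituted diene is acid-sensitive.

**Step 8**
Reactants: 12 diene alcohol
Product: 13 endo-1,3,5,7,8-pentamethylbicyclo[4.2.0]octa-2,4-diene-7-carbaldehyde
Conditions: n-Pr4N[RuO4] (5 mol %), N-methylmorpholine N-oxide, 4 Å molecular sieves, CH2Cl2, rt
Reagents that add atoms: none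
Why: The Ley–Griffith oxidation is neutral and catalytic and stops at the aldehyde, whose α-carbon C7 is quaternary and therefore cannot epimerise.

**Step 9**
Reactants: 13 aldehyde; 14 methyl 2-methyl-3-oxopentanoate
Product: 16 methyl 5-hydroxy-2,4-dimethyl-3-oxo-5-(endo-1,3,5,7,8-pentamethylbicyclo[4.2.0]octa-2,4-dien-7-yl)pentanoate (diastereomer mixture in the chain), via dilithium dianion 15 (not isolated)
Conditions: 14 (2 equiv), LiN(i-Pr)2 (4.2 equiv), THF, −78 to 0 °C; then 13, −78 °C; aq. NH4Cl
Reagents that add atoms: none
Why: In this γ-selective aldol addition of a β-keto ester dianion the terminal, more basic carbanion of 15 attacks the non-enolisable aldehyde, and the three new chain stereocentres, formed as a mixture, all become sp2 centres by step 11.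

**Step 10**
Reactants: 16 aldol adduct
Product: 17 methyl 2,4-dimethyl-3,5-dioxo-5-(endo-1,3,5,7,8-pentamethylbicyclo[4.2.0]octa-2,4-dien-7-yl)pentanoate
Conditions: Dess–Martin periodinane (1.2 equiv), CH2Cl2, 0 °C to rt
Reagents that add atoms: none
Why: Dess–Martin oxidation converts the β-hydroxy ketone into the 1,3-diketone under nearly neutral conditions that tolerate the diene and the β-keto ester.

**Step 11**
Reactants: 17 diketo ester
Product: 18 4-hydroxy-3,5-dimethyl-6-(endo-1,3,5,7,8-pentamethylbicyclo[4.2.0]octa-2,4-dien-7-yl)-2H-pyran-2-one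
Conditions: 1,8-diazabicyclo[5.4.0]undec-7-ene (DBU, 2 equiv), toluene, rt to 40 °C; aq. citric acid work-up
Reagents that add atoms: none
Why: In this base-induced cyclisation of a 3,5-diketo ester to a 4-hydroxy-2-pyrone the enol oxygen of the C7-bound ketone attacks the ester carbonyl (6-exo-trig), methanol is lost and enolisation makes the ring aromatic, which removes the remaining chain stereocentres.

**Step 12**
Reactants: 18 hydroxy-α-pyrone
Product: 20 2-methoxy-3,5-dimethyl-6-(endo-1,3,5,7,8-pentamethylbicyclo[4.2.0]octa-2,4-dien-7-yl)-4H-pyran-4-one, via hydroxymethoxypyrylium triflate 19 (not isolated)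
Conditions: MeOTf (1.5 equiv), 2,6-di-tert-butyl-4-methylpyridine (2 equiv), CH2Cl2, 0 °C to rt, dark
Reagents that add atoms: methyl trifluoromethanesulfonate (MeOTf), COS(=O)(=O)C(F)(F)F
Why: In the O-methylation of a neutral 4-hydroxy-2-pyrone with a hard methylating agent the pyrone reacts at its most basic site, the lactone carbonyl oxygen, and the hindered, non-nucleophilic pyridine deprotonates pyrylium 19 to the 2-methoxy-4-pyrone before the acid can reach the diene.

**Step 13**
Reactants: 20 methoxy-γ-pyrone diene
Product: 21 2-methoxy-3,5-dimethyl-6-[(1R,2R,5S,6R,7S,8R)-1,3,5,7,8-pentamethyl-2,5-epidioxybicyclo[4.2.0]oct-3-en-7-yl]-4H-pyran-4-one (target)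
Conditions: O2, 5,10,15,20-tetraphenylporphyrin (1 mol %), visible light, CH2Cl2, 0 °C
Reagents that add atoms: dioxygen, O=O
Why: In this [4+2] cycloaddition of singlet oxygen to an s-cis cyclohexa-1,3-diene the concave face is closed by the cyclobutane and its endo pyronyl group, so O2 should add from the convex face that carries C6–H and the C1 methyl; this sets C2 and C5 together, and the visible light is not absorbed by the pyrone.

**Compound list**
1 | 2,4,6-trimethylphenol | Cc1cc(C)c(O)c(C)c1 | starting material
2 | (E)-2-methylbut-2-en-1-ol | C/C=C(\C)CO | starting material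
3 | 4-[(E)-2-methylbut-2-enyloxy]-2,4,6-trimethylcyclohexa-2,5-dien-1-one (achiral) | C/C=C(\C)COC1(C)C=C(C)C(=O)C(C)=C1 | intermediate
4 | triplet 1,4-biradical after C6–C7 bonding (tetrahydrofuran closed, radical centres at C1 and C8, drawn without the Lewis acid; not isolated) | C[CH][C@]1(C)CO[C@]2(C)C=C(C)C(=O)[C](C)[C@H]12 | intermediate
5 | tricyclic photoadduct; cis-fused, C5–O–CH2–C7 bridge on the concave face, C6–H and the methyls at C1, C7 and C8 all exo | O1C[C@@]2(C)[C@H](C)[C@@]3(C)C(=O)C(C)=C[C@]1(C)[C@@H]23 | intermediate
6 | bis(diiodosamarium) salt of the CH2O alkoxide and C2 dienolate (not isolated) | [Sm+3].[Sm+3].[I-].[I-].[I-].[I-].[O-]C[C@@]1(C)[C@H](C)[C@@]2(C)C([O-])=C(C)C=C(C)[C@@H]12 | intermediate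
7 | hydroxy β,γ-enone; CH2OH endo, C1, C6, C7 and C8 as in 5, C3 epimers | OC[C@@]1(C)[C@H](C)[C@@]2(C)C(=O)C(C)C=C(C)[C@@H]12 | intermediate
8 | TBS ether of 7 | CC(C)(C)[Si](C)(C)OC[C@@]1(C)[C@H](C)[C@@]2(C)C(=O)C(C)C=C(C)[C@@H]12 | intermediate
9 | potassium dienolate of 8 (not isolated) | [K+].CC(C)(C)[Si](C)(C)OC[C@@]1(C)[C@H](C)[C@@]2(C)C([O-])=C(C)C=C(C)[C@@H]12 | intermediate
10 | C2 dienyl triflate | CC(C)(C)[Si](C)(C)OC[C@@]1(C)[C@H](C)[C@@]2(C)C(OS(=O)(=O)C(F)(F)F)=C(C)C=C(C)[C@@H]12 | intermediate
11 | silyl-protected bicyclo[4.2.0]octa-2,4-diene | CC(C)(C)[Si](C)(C)OC[C@@]1(C)[C@H](C)[C@@]2(C)C=C(C)C=C(C)[C@@H]12 | intermediate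
12 | diene alcohol (CH2OH endo) | OC[C@@]1(C)[C@H](C)[C@@]2(C)C=C(C)C=C(C)[C@@H]12 | intermediate
13 | diene aldehyde (CHO endo) | O=C[C@@]1(C)[C@H](C)[C@@]2(C)C=C(C)C=C(C)[C@@H]12 | intermediate
14 | methyl 2-methyl-3-oxopentanoate | CCC(=O)C(C)C(=O)OC | starting material
15 | dilithium dianion of 14 (not isolated) | [Li+].[Li+].CC=C([O-])C(C)=C([O-])OC | intermediate
16 | δ-hydroxy-β-keto ester (chain diastereomers) | COC(=O)C(C)C(=O)C(C)C(O)[C@@]1(C)[C@H](C)[C@@]2(C)C=C(C)C=C(C)[C@@H]12 | intermediate
17 | 3,5-diketo ester | COC(=O)C(C)C(=O)C(C)C(=O)[C@@]1(C)[C@H](C)[C@@]2(C)C=C(C)C=C(C)[C@@H]12 | intermediate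
18 | 4-hydroxy-2-pyrone | O=c1oc([C@@]2(C)[C@H](C)[C@@]3(C)C=C(C)C=C(C)[C@@H]23)c(C)c(O)c1C | intermediate
19 | 4-hydroxy-2-methoxypyrylium triflate (not isolated) | COc1[o+]c([C@@]2(C)[C@H](C)[C@@]3(C)C=C(C)C=C(C)[C@@H]23)c(C)c(O)c1C.[O-]S(=O)(=O)C(F)(F)F | intermediate
20 | 2-methoxy-4-pyrone diene (pyronyl endo) | COc1oc([C@@]2(C)[C@H](C)[C@@]3(C)C=C(C)C=C(C)[C@@H]23)c(C)c(=O)c1C | intermediate
21 | CNP0183511.1, endoperoxide on the convex face | COc1oc([C@@]2(C)[C@H](C)[C@@]3(C)[C@@H]4OO[C@@](C)(C=C4C)[C@@H]23)c(C)c(=O)c1C | target

Total step count: 13. Longest linear sequence: 13 steps (1 to 21).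

**Steps most likely to fail**

**Step 2 (bears the label).**
- What may go wrong: the catalyst may discriminate poorly between the two enantiotopic enones, because the α-carbons carry methyl rather than hydrogen and offer no second contact. Unbound dienone may give a racemic background reaction. The Lewis acid may also induce a dienone–phenol shift of the quinol ether.
- Fallback, from 3 back to 5, with known chemistry only:
  - Irradiation of 3 at 366 nm without additive (CH2Cl2, rt) would give the racemic photoadduct F1.
  - Luche reduction (NaBH4, CeCl3·7H2O, MeOH, 0 °C, hydride from the convex face) would give the racemic allylic alcohol F2.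
  - Acylation with (1S,4R)-camphanic chloride (Et3N, 4-(dimethylamino)pyridine, CH2Cl2) would give the wanted camphanate F3 and the mirror-series camphanate F4. These would be separated by crystallisation or chromatography, and the configuration read from a crystal structure.
  - Methanolysis of F3 (K2CO3, MeOH) would free the enantiopure allylic alcohol F5, and Dess–Martin oxidation would return 5.

**Step 3.**
- What may go wrong: the ketyl may fragment the C1–C8 cyclobutane bond in competition with C5–O scission, and the liberated ketone may be over-reduced.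
- Fallback, from 5 to 12, avoiding electron transfer altogether:
  - Condensation of 5 with TsNHNH2 (cat. TsOH, EtOH, reflux) would give the tosylhydrazone F6.
  - Catecholborane (CHCl3, −10 °C) and then NaOAc·3H2O (warming) would produce the allylic diazene F7.
  - Retro-ene loss of N2 from F7 moves the double bond to C2=C3 and places hydrogen on C4, giving the transposed tricyclic ether F8.
  - Eliminative ring opening with LiN(i-Pr)2/KOt-Bu (THF, −78 to 0 °C) removes an allylic C4–H and expels the C5 alkoxide. This would give 12 directly and bypass 7 to 11.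

**Step 12.**
- What may go wrong: methylation may occur at the C4 oxygen instead of the lactone carbonyl, and the electron-rich diene may be protonated or cyclise cationically at the strongly acidic pyrylium stage.
- Fallback, from 10 to 20: the diene is kept deactivated as its triflate until the pyrone is finished.
  - HF·pyridine (THF, 0 °C) would give the triflate alcohol F9, and n-Pr4N[RuO4]/N-methylmorpholine N-oxide the triflate aldehyde F10.
  - Addition of dianion 15 at −78 °C would give the aldol adduct F11, and Dess–Martin oxidation the diketo ester F12.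
  - DBU would give the hydroxypyrone triflate F13.
  - The conditions of step 12 would lead through the pyrylium salt F14 to the methoxy-γ-pyrone triflate F15.
  - The formate reduction of step 6 (Pd(OAc)2, PPh3, HCO2H, n-Bu3N, DMF, 40 °C) would then give 20.

**Further compounds**
F1 | step 2 | racemic photoadduct (5 and its mirror image) | O1C[C@@]2(C)[C@H](C)[C@@]3(C)C(=O)C(C)=C[C@]1(C)[C@@H]23.O1C[C@]2(C)[C@@H](C)[C@]3(C)C(=O)C(C)=C[C@@]1(C)[C@H]23
F2 | step 2 | racemic C2 allylic alcohol (OH on the cyclobutane side) | O1C[C@@]2(C)[C@H](C)[C@@]3(C)[C@@H](O)C(C)=C[C@]1(C)[C@@H]23.O1C[C@]2(C)[C@@H](C)[C@]3(C)[C@H](O)C(C)=C[C@@]1(C)[C@H]23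
F3 | step 2 | (1S,4R)-camphanate of the wanted alcohol | O1C[C@@]2(C)[C@H](C)[C@@]3(C)[C@@H](OC(=O)[C@@]45CC[C@@](C)(C(=O)O4)C5(C)C)C(C)=C[C@]1(C)[C@@H]23
F4 | step 2 | (1S,4R)-camphanate of the mirror-series alcohol | O1C[C@]2(C)[C@@H](C)[C@]3(C)[C@H](OC(=O)[C@@]45CC[C@@](C)(C(=O)O4)C5(C)C)C(C)=C[C@@]1(C)[C@H]23
F5 | step 2 | enantiopure C2 allylic alcohol | O1C[C@@]2(C)[C@H](C)[C@@]3(C)[C@@H](O)C(C)=C[C@]1(C)[C@@H]23
F6 | step 3 | tosylhydrazone of 5 | O1C[C@@]2(C)[C@H](C)[C@@]3(C)C(=NNS(=O)(=O)c4ccc(C)cc4)C(C)=C[C@]1(C)[C@@H]23
F7 | step 3 | allylic diazene at C2 (not isolated) | O1C[C@@]2(C)[C@H](C)[C@@]3(C)C(N=N)C(C)=C[C@]1(C)[C@@H]23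
F8 | step 3 | tricyclic ether with C2=C3 alkene and C4 methylene | O1C[C@@]2(C)[C@H](C)[C@@]3(C)C=C(C)C[C@]1(C)[C@@H]23
F9 | step 12 | dienyl triflate alcohol | OC[C@@]1(C)[C@H](C)[C@@]2(C)C(OS(=O)(=O)C(F)(F)F)=C(C)C=C(C)[C@@H]12
F10 | step 12 | dienyl triflate aldehyde | O=C[C@@]1(C)[C@H](C)[C@@]2(C)C(OS(=O)(=O)C(F)(F)F)=C(C)C=C(C)[C@@H]12
F11 | step 12 | dienyl triflate aldol adduct | COC(=O)C(C)C(=O)C(C)C(O)[C@@]1(C)[C@H](C)[C@@]2(C)C(OS(=O)(=O)C(F)(F)F)=C(C)C=C(C)[C@@H]12
F12 | step 12 | dienyl triflate diketo ester | COC(=O)C(C)C(=O)C(C)C(=O)[C@@]1(C)[C@H](C)[C@@]2(C)C(OS(=O)(=O)C(F)(F)F)=C(C)C=C(C)[C@@H]12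
F13 | step 12 | dienyl triflate 4-hydroxy-2-pyrone | O=c1oc([C@@]2(C)[C@H](C)[C@@]3(C)C(OS(=O)(=O)C(F)(F)F)=C(C)C=C(C)[C@@H]23)c(C)c(O)c1C
F14 | step 12 | dienyl triflate hydroxymethoxypyrylium triflate (not isolated) | COc1[o+]c([C@@]2(C)[C@H](C)[C@@]3(C)C(OS(=O)(=O)C(F)(F)F)=C(C)C=C(C)[C@@H]23)c(C)c(O)c1C.[O-]S(=O)(=O)C(F)(F)F
F15 | step 12 | dienyl triflate 2-methoxy-4-pyrone | COc1oc([C@@]2(C)[C@H](C)[C@@]3(C)C(OS(=O)(=O)C(F)(F)F)=C(C)C=C(C)[C@@H]23)c(C)c(=O)c1C
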